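Numbering follows the tetralin core: C1 (methyl), C4 (side chain C11–C16), aromatic ring A = C4a, C5, C6 (ester), C7, C8 (oxygens), C8a; ring B = C1–C4. Everything rests on cutting ring A at C5–C6 and C8–C8a. Ring B, with its trans C1/C4 stereocentres, is the p-menthane ring of reduced (R)-carvone; its ketone carbon and formylated α-methylene become C8a and C4a. One [3+3] condensation of this 2-hydroxymethylene ketone with a 4-alkoxyacetoacetate closes ring A and installs the C6 ester, C7 hydroxyl and C8 oxygen in the final pattern. The alkoxy group is benzyl, so the last hydrogenation also unmasks the catechol. The isopropenyl group is then grown into C11–C16.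

Key step: step 3

Assumption: methyl 4-(benzyloxy)-3-oxobutanoate and (4R)-4-benzyl-3-propanoyl-1,3-oxazolidin-2-one are bought; the ligand antipode in step 6 is assigned by analogy with ruthenium BINAP hydrogenations of 2-substituted allylic alcohols that carry a ring stereocentre.

Locants: compound names use tetrahydronaphthalene numbering (its C5, C8, C2, C3, C4 are C1, C4, C6, C7, C8 of the overview numbering, which the Why lines keep).

Step 1
Reactants: 1 (R)-(−)-carvone
Product: 3 (2R,5R)-2-methyl-5-(prop-1-en-2-yl)cyclohexan-1-one, via lithium enolate 2 (not isolated)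
Conditions: LiBH(s-Bu)3 (1.1 equiv), THF, −78 °C; then H2O
Reagents that add atoms: none
Why: Conjugate (1,4) hydride reduction of the enone gives lithium enolate 2, and its axial protonation on the chair with the isopropenyl group equatorial should place the new methyl trans to it, which is also the more stable epimer (any cis epimer is removed by chromatography), so this centre is set by the carvone centre.

Step 2
Reactants: 3 (2R,5R)-2-methyl-5-(prop-1-en-2-yl)cyclohexan-1-one, 4 ethyl formate
Product: 5 (2Z,3S,6R)-2-(hydroxymethylidene)-6-methyl-3-(prop-1-en-2-yl)cyclohexan-1-one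
Conditions: NaH (2 equiv), HCO2Et (3 equiv), EtOH (cat.), THF, 0 °C → rt; then aq. HCl
Reagents that add atoms: ethyl formate 4, CCOC=O
Why: Crossed Claisen condensation with ethyl formate, in which only acylation at the α-methylene gives an enolisable β-keto aldehyde whose sodium salt drives the equilibrium, so the formyl group should enter next to the isopropenyl-bearing carbon while the basic medium keeps the α-methyl centre at its trans equilibrium position.

Step 3
Reactants: 5 (2Z,3S,6R)-2-(hydroxymethylidene)-6-methyl-3-(prop-1-en-2-yl)cyclohexan-1-one, 6 methyl 4-(benzyloxy)-3-oxobutanoate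
Product: 8 methyl (5R,8S)-4-(benzyloxy)-3-hydroxy-5-methyl-8-(prop-1-en-2-yl)-5,6,7,8-tetrahydronaphthalene-2-carboxylate, via Knoevenagel adduct 7 (not isolated)
Conditions: piperidine (0.3 equiv), AcOH (0.3 equiv), PhMe, reflux, Dean–Stark; then NaOMe (1.5 equiv), MeOH, 50 °C; AcOH quench
Reagents that add atoms: methyl 4-(benzyloxy)-3-oxobutanoate 6, COC(=O)CC(=O)COCc1ccccc1
Why: The doubly activated C2 of the keto ester condenses with the formyl carbon (Knoevenagel condensation through the piperidine enaminone) to give adduct 7 and the C5–C6 bond; the enol or enolate of the side-chain ketone then adds through its benzyloxy-bearing carbon to the ring ketone (intramolecular aldol, C8–C8a), and loss of water with enolisation of the C7 carbonyl gives the aromatic salicylate, methoxide in methanol returning any O-cyclised or uncyclised material to this irreversible outlet. The closest known reaction type is the base-mediated [3+3] benzannulation of 2-hydroxymethylene cycloalkanones with acetonedicarboxylate or acetoacetate esters, here run with a 4-alkoxy partner. Ring A closes in a 6-(enolendo)-exo-trig aldol mode. No stereocentre is formed; C1 and C4 come from carvone, and the buffered first stage is meant to limit enolisation toward C1 before aromatisation makes that centre benzylic and fixed. The step needs the C2 carbanion at the aldehyde carbon and the alkoxy-bearing carbon at the ketone, which the acidity order of the two nucleophilic sites and the higher electrophilicity of the formyl group should secure, and the ketone has a methylene on one side only, so only one orientation of annulation is possible.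

Step 4
Reactants: 8 methyl (5R,8S)-4-(benzyloxy)-3-hydroxy-5-methyl-8-(prop-1-en-2-yl)-5,6,7,8-tetrahydronaphthalene-2-carboxylate, 9 benzyl bromide
Product: 10 methyl (5R,8S)-3,4-bis(benzyloxy)-5-methyl-8-(prop-1-en-2-yl)-5,6,7,8-tetrahydronaphthalene-2-carboxylate
Conditions: BnBr (1.3 equiv), K2CO3 (2 equiv), DMF, 60 °C
Reagents that add atoms: benzyl bromide 9, BrCc1ccccc1
Why: Williamson etherification of the hydrogen-bonded salicylate phenol; the second benzyl group shields the oxidisable catechol monoether through steps 5 to 11 and leaves together with the first in step 12.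

Step 5
Reactants: 10 methyl (5R,8S)-3,4-bis(benzyloxy)-5-methyl-8-(prop-1-en-2-yl)-5,6,7,8-tetrahydronaphthalene-2-carboxylate
Product: 11 methyl (5R,8R)-3,4-bis(benzyloxy)-8-(3-hydroxyprop-1-en-2-yl)-5-methyl-5,6,7,8-tetrahydronaphthalene-2-carboxylate
Conditions: SeO2 (0.5 equiv), t-BuOOH (3 equiv), CH2Cl2, 0 °C → rt
Reagents that add atoms: tert-butyl hydroperoxide, CC(C)(C)OO (oxygen relayed through SeO2, O=[Se]=O)
Why: Selenium dioxide allylic hydroxylation (ene reaction then 2,3-sigmatropic shift) of the 1,1-disubstituted alkene, expected at the methyl group because the tertiary C4–H lies in the alkene plane in the rotamer free of allylic strain and is poorly aligned for the ene step, with the hydroperoxide re-oxidising selenium so that the reaction should stop at the alcohol.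

Step 6
Reactants: 11 methyl (5R,8R)-3,4-bis(benzyloxy)-8-(3-hydroxyprop-1-en-2-yl)-5-methyl-5,6,7,8-tetrahydronaphthalene-2-carboxylate
Product: 12 methyl (5R,8S)-3,4-bis(benzyloxy)-8-[(2R)-1-hydroxypropan-2-yl]-5-methyl-5,6,7,8-tetrahydronaphthalene-2-carboxylate
Conditions: Ru(OAc)2[(R)-BINAP] (2 mol%), H2 (100 atm), MeOH–CH2Cl2, 25 °C
Reagents that add atoms: none
Why: Ruthenium–BINAP asymmetric hydrogenation of a 2-substituted allylic alcohol, in which the alcohol binds the metal as alkoxide and both hydrogens are delivered to the alkene face chosen by the ligand, so C11 is set under catalyst control while benzyl ethers, ester and arene stay inert.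

Step 7
Reactants: 12 methyl (5R,8S)-3,4-bis(benzyloxy)-8-[(2R)-1-hydroxypropan-2-yl]-5-methyl-5,6,7,8-tetrahydronaphthalene-2-carboxylate
Product: 13 methyl (5R,8S)-3,4-bis(benzyloxy)-5-methyl-8-[(2R)-1-oxopropan-2-yl]-5,6,7,8-tetrahydronaphthalene-2-carboxylate
Conditions: Dess–Martin periodinane (1.3 equiv), CH2Cl2, 0 °C → rt; used crude
Reagents that add atoms: none
Why: Dess–Martin oxidation of the primary alcohol to the aldehyde under neutral conditions, which should leave the adjacent C11 centre intact when the aldehyde is used at once.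

Step 8
Reactants: 13 methyl (5R,8S)-3,4-bis(benzyloxy)-5-methyl-8-[(2R)-1-oxopropan-2-yl]-5,6,7,8-tetrahydronaphthalene-2-carboxylate, 14 methyltriphenylphosphonium bromide
Product: 15 methyl (5R,8S)-3,4-bis(benzyloxy)-8-[(2S)-but-3-en-2-yl]-5-methyl-5,6,7,8-tetrahydronaphthalene-2-carboxylate
Conditions: Ph3PCH3Br (1.5 equiv), KN(SiMe3)2 (1.4 equiv), THF, −78 °C → 0 °C
Reagents that add atoms: methyltriphenylphosphonium bromide 14, C[P+](c1ccccc1)(c1ccccc1)c1ccccc1.[Br-]
Why: Wittig methylenation with the non-stabilised ylide, which should add to the aldehyde at low temperature much faster than it deprotonates C11 or attacks the hindered aryl ester.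

Step 9
Reactants: 16 (4R)-4-benzyl-3-propanoyl-1,3-oxazolidin-2-one, 17 allyl iodide
Product: 19 (4R)-4-benzyl-3-[(2S)-2-methylpent-4-enoyl]-1,3-oxazolidin-2-one, via sodium enolate 18 (not isolated)
Conditions: NaN(SiMe3)2 (1.1 equiv), THF, −78 °C; then allyl iodide (3 equiv), −78 °C → −40 °C
Reagents that add atoms: allyl iodide 17, C=CCI
Why: Evans asymmetric alkylation, in which the chelated Z sodium enolate 18 is allylated on the face opposite the benzyl group of the auxiliary, setting the S centre that becomes C15.

Step 10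
Reactants: 19 (4R)-4-benzyl-3-[(2S)-2-methylpent-4-enoyl]-1,3-oxazolidin-2-one
Product: 20 (2S)-2-methylpent-4-en-1-ol
Conditions: LiBH4 (1.5 equiv), H2O (1.5 equiv), Et2O, 0 °C
Reagents that add atoms: none
Why: Reductive cleavage of the N-acyl oxazolidinone by lithium borohydride at the exocyclic carbonyl, which should give the primary alcohol without touching the α-centre and release the auxiliary.

Step 11
Reactants: 15 methyl (5R,8S)-3,4-bis(benzyloxy)-8-[(2S)-but-3-en-2-yl]-5-methyl-5,6,7,8-tetrahydronaphthalene-2-carboxylate, 20 (2S)-2-methylpent-4-en-1-ol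
Product: 21 methyl (5R,8S)-3,4-bis(benzyloxy)-8-[(2S,3E,6S)-7-hydroxy-6-methylhept-3-en-2-yl]-5-methyl-5,6,7,8-tetrahydronaphthalene-2-carboxylate
Conditions: second-generation Hoveyda–Grubbs catalyst RuCl2(H2IMes)(=CH-C6H4-2-OiPr) (5 mol%), 20 (3 equiv), CH2Cl2, 40 °C
Reagents that add atoms: (2S)-2-methylpent-4-en-1-ol 20, C=CC[C@H](C)CO
Why: Olefin cross-metathesis, in which the α-branched alkene of 15 homodimerises slowly and should be captured by the unhindered alkene of 20 used in excess, forming C12=C13 with loss of ethene; the alkene geometry is irrelevant and no stereocentre is involved.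

Step 12
Reactants: 21 methyl (5R,8S)-3,4-bis(benzyloxy)-8-[(2S,3E,6S)-7-hydroxy-6-methylhept-3-en-2-yl]-5-methyl-5,6,7,8-tetrahydronaphthalene-2-carboxylate
Product: 23 methyl (5R,8S)-3,4-dihydroxy-8-[(2S,6S)-7-hydroxy-6-methylheptan-2-yl]-5-methyl-5,6,7,8-tetrahydronaphthalene-2-carboxylate (target), via saturated dibenzyl ether 22 (not isolated)
Conditions: H2 (1 atm), PtO2 (5 mol%), EtOAc, rt; then Pd/C (10 wt%), MeOH, H2 (1 atm), rt
Reagents that add atoms: none
Why: Catalytic hydrogenation in two stages, platinum saturating C12=C13 without double-bond migration toward C11 and palladium then hydrogenolysing both aryl benzyl ethers, while the methyl ester, the primary alcohol and the four stereocentres are untouched.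

Compound list

1 | (R)-(−)-carvone, (5R)-2-methyl-5-(prop-1-en-2-yl)cyclohex-2-en-1-one | CC1=CC[C@H](CC1=O)C(C)=C | starting material
2 | lithium (5R)-2-methyl-5-(prop-1-en-2-yl)cyclohex-1-en-1-olate (lithium enolate) | CC1=C([O-])C[C@@H](CC1)C(C)=C.[Li+] | intermediate
3 | (2R,5R)-2-methyl-5-(prop-1-en-2-yl)cyclohexan-1-one (trans-dihydrocarvone) | C[C@@H]1CC[C@@H](C(C)=C)CC1=O | intermediate
4 | ethyl formate | CCOC=O | starting material
5 | (2Z,3S,6R)-2-(hydroxymethylidene)-6-methyl-3-(prop-1-en-2-yl)cyclohexan-1-one | C[C@@H]1CC[C@@H](C(C)=C)/C(=C/O)C1=O | intermediate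
6 | methyl 4-(benzyloxy)-3-oxobutanoate | COC(=O)CC(=O)COCc1ccccc1 | starting material
7 | methyl 4-(benzyloxy)-2-{[(3R,6R)-3-methyl-2-oxo-6-(prop-1-en-2-yl)cyclohexyl]methylidene}-3-oxobutanoate (Knoevenagel adduct; ring C1 and alkene geometry undefined, in equilibrium with its dienol tautomers) | C[C@@H]1CC[C@@H](C(C)=C)C(C=C(C(=O)OC)C(=O)COCc2ccccc2)C1=O | intermediate
8 | methyl (5R,8S)-4-(benzyloxy)-3-hydroxy-5-methyl-8-(prop-1-en-2-yl)-5,6,7,8-tetrahydronaphthalene-2-carboxylate | COC(=O)c1cc2c(c(OCc3ccccc3)c1O)[C@H](C)CC[C@H]2C(C)=C | intermediate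
9 | benzyl bromide | BrCc1ccccc1 | starting material
10 | methyl (5R,8S)-3,4-bis(benzyloxy)-5-methyl-8-(prop-1-en-2-yl)-5,6,7,8-tetrahydronaphthalene-2-carboxylate | COC(=O)c1cc2c(c(OCc3ccccc3)c1OCc4ccccc4)[C@H](C)CC[C@H]2C(C)=C | intermediate
11 | methyl (5R,8R)-3,4-bis(benzyloxy)-8-(3-hydroxyprop-1-en-2-yl)-5-methyl-5,6,7,8-tetrahydronaphthalene-2-carboxylate | COC(=O)c1cc2c(c(OCc3ccccc3)c1OCc4ccccc4)[C@H](C)CC[C@H]2C(=C)CO | intermediate
12 | methyl (5R,8S)-3,4-bis(benzyloxy)-8-[(2R)-1-hydroxypropan-2-yl]-5-methyl-5,6,7,8-tetrahydronaphthalene-2-carboxylate | COC(=O)c1cc2c(c(OCc3ccccc3)c1OCc4ccccc4)[C@H](C)CC[C@H]2[C@@H](C)CO | intermediate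
13 | methyl (5R,8S)-3,4-bis(benzyloxy)-5-methyl-8-[(2R)-1-oxopropan-2-yl]-5,6,7,8-tetrahydronaphthalene-2-carboxylate | COC(=O)c1cc2c(c(OCc3ccccc3)c1OCc4ccccc4)[C@H](C)CC[C@H]2[C@@H](C)C=O | intermediate
14 | methyltriphenylphosphonium bromide | C[P+](c1ccccc1)(c1ccccc1)c1ccccc1.[Br-] | starting material
15 | methyl (5R,8S)-3,4-bis(benzyloxy)-8-[(2S)-but-3-en-2-yl]-5-methyl-5,6,7,8-tetrahydronaphthalene-2-carboxylate | COC(=O)c1cc2c(c(OCc3ccccc3)c1OCc4ccccc4)[C@H](C)CC[C@H]2[C@@H](C)C=C | intermediate
16 | (4R)-4-benzyl-3-propanoyl-1,3-oxazolidin-2-one | CCC(=O)N1[C@H](Cc2ccccc2)COC1=O | starting material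
17 | allyl iodide (3-iodoprop-1-ene) | C=CCI | starting material
18 | sodium (Z)-enolate of 16 | C/C=C(\[O-])N1[C@H](Cc2ccccc2)COC1=O.[Na+] | intermediate
19 | (4R)-4-benzyl-3-[(2S)-2-methylpent-4-enoyl]-1,3-oxazolidin-2-one | C=CC[C@H](C)C(=O)N1[C@H](Cc2ccccc2)COC1=O | intermediate
20 | (2S)-2-methylpent-4-en-1-ol | C=CC[C@H](C)CO | intermediate
21 | methyl (5R,8S)-3,4-bis(benzyloxy)-8-[(2S,3E,6S)-7-hydroxy-6-methylhept-3-en-2-yl]-5-methyl-5,6,7,8-tetrahydronaphthalene-2-carboxylate (E shown; both alkene isomers converge in step 12) | COC(=O)c1cc2c(c(OCc3ccccc3)c1OCc4ccccc4)[C@H](C)CC[C@H]2[C@@H](C)/C=C/C[C@H](C)CO | intermediate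
22 | methyl (5R,8S)-3,4-bis(benzyloxy)-8-[(2S,6S)-7-hydroxy-6-methylheptan-2-yl]-5-methyl-5,6,7,8-tetrahydronaphthalene-2-carboxylate (saturated dibenzyl ether) | COC(=O)c1cc2c(c(OCc3ccccc3)c1OCc4ccccc4)[C@H](C)CC[C@H]2[C@@H](C)CCC[C@H](C)CO | intermediate
23 | methyl (5R,8S)-3,4-dihydroxy-8-[(2S,6S)-7-hydroxy-6-methylheptan-2-yl]-5-methyl-5,6,7,8-tetrahydronaphthalene-2-carboxylate | COC(=O)c1cc2c(c(O)c1O)[C@H](C)CC[C@H]2[C@@H](C)CCC[C@H](C)CO | target

Total steps: 12. Longest linear sequence: 10 (steps 1–8, 11, 12); steps 9 and 10 make the side-chain alkene.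

Steps most likely to fail

Step 3. The sequence may stall at the Knoevenagel stage or divert to O-cyclisation (enol lactonisation to a 2-pyranone), and enolisation toward C1 before aromatisation may erode the trans relationship. The fallback sets out from ketone 3 and builds ring A by cycloaddition instead of condensation. The kinetic lithium enolate of 3 (LiN(i-Pr)2, THF, −78 °C) is condensed with dimethyl (methoxymethylene)malonate and lactonised (TsOH, PhMe, reflux) to the fused methyl 2-oxo-2H-chromene-3-carboxylate F1. An inverse-electron-demand Diels–Alder reaction of this 3-carbomethoxy-2-pyrone with 1,1,2-trimethoxyethene (PhMe, 140 °C, sealed tube), followed in the same pot by loss of CO2 and methanol, should give the dimethyl ether F2; the nucleophilic dienophile carbon bonds to C8a and the acetal carbon to C6, so the substitution pattern is the same. BBr3 (CH2Cl2, −78 °C → 0 °C) should give the catechol F3, and double benzylation (BnBr, K2CO3, DMF) comes back to the route at 10.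

Step 5. The ene oxidation may take the benzylic, allylic C4–H in place of a methyl hydrogen, or run on to the enal and attack the electron-rich ring. The fallback sets out from 10 and avoids allylic oxidation. Hydroboration with 9-borabicyclo[3.3.1]nonane (THF, 0 °C → rt) and oxidation with NaBO3·4H2O should give alcohol 12 together with its C11 epimer F4 under substrate control; chromatographic separation returns to the route at 12 and bypasses steps 5 and 6.

Step 6. Facial selectivity may be poor if the bias of the C4 centre opposes the catalyst, and the alkene may isomerise before reduction. The fallback sets out from 11 and moves the directing group to a carboxylic acid. MnO2 (CH2Cl2) should give the enal F5 and Pinnick oxidation (NaClO2, NaH2PO4, 2-methyl-2-butene, t-BuOH–H2O) the 2-substituted acrylic acid F6. Carboxylate-directed hydrogenation with Ru(OAc)2[(R)-BINAP] (H2 100 atm, MeOH), the well-studied class of α-substituted acrylic acids, should give the saturated acid F7. BH3·SMe2 (THF, 0 °C) reduces the acid in the presence of the aryl ester and comes back to the route at 12.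

Further compounds

F1 | step 3 | methyl (5S,8R)-8-methyl-2-oxo-5-(prop-1-en-2-yl)-5,6,7,8-tetrahydro-2H-chromene-3-carboxylate | COC(=O)C1=CC2=C(OC1=O)[C@H](C)CC[C@H]2C(C)=C
F2 | step 3 | methyl (5R,8S)-3,4-dimethoxy-5-methyl-8-(prop-1-en-2-yl)-5,6,7,8-tetrahydronaphthalene-2-carboxylate | COC(=O)c1cc2c(c(OC)c1OC)[C@H](C)CC[C@H]2C(C)=C
F3 | step 3 | methyl (5R,8S)-3,4-dihydroxy-5-methyl-8-(prop-1-en-2-yl)-5,6,7,8-tetrahydronaphthalene-2-carboxylate | COC(=O)c1cc2c(c(O)c1O)[C@H](C)CC[C@H]2C(C)=C
F4 | step 5 | methyl (5R,8S)-3,4-bis(benzyloxy)-8-[(2S)-1-hydroxypropan-2-yl]-5-methyl-5,6,7,8-tetrahydronaphthalene-2-carboxylate (C11 epimer of 12) | COC(=O)c1cc2c(c(OCc3ccccc3)c1OCc4ccccc4)[C@H](C)CC[C@H]2[C@H](C)CO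
F5 | step 6 | methyl (5R,8R)-3,4-bis(benzyloxy)-5-methyl-8-(3-oxoprop-1-en-2-yl)-5,6,7,8-tetrahydronaphthalene-2-carboxylate | COC(=O)c1cc2c(c(OCc3ccccc3)c1OCc4ccccc4)[C@H](C)CC[C@H]2C(=C)C=O
F6 | step 6 | acrylic acid of F5 (CO2H in place of CHO), 2-substituted prop-2-enoic acid on C4 of the (5R,8R) core | COC(=O)c1cc2c(c(OCc3ccccc3)c1OCc4ccccc4)[C@H](C)CC[C@H]2C(=C)C(O)=O
F7 | step 6 | (2R)-propanoic acid of 12 (CO2H in place of CH2OH) on the (5R,8S) core | COC(=O)c1cc2c(c(OCc3ccccc3)c1OCc4ccccc4)[C@H](C)CC[C@H]2[C@@H](C)C(O)=O
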